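Numbering: C1 is the lactone carbonyl, C26 the chain terminus. The plan cuts the dihydropyranone ring at C3–C4 and C5–O and traces both cuts back to one terminal C4=C5 alkene on a C7 homoallylic carbinol. The feature used is the 1,3-syn relationship between the C7 carbinol and the oxygen on C5 of the lactone ring, plus a C4 carbon that has to be joined to C3 afterwards. Cyclisation of the C7 tert-butyl carbonate with iodine monobromide makes the C5–O bond, fixes C5 from C7 and leaves iodide on C4 in a single operation. Its precursor 18 is the C4–C26 chain with the Boc carbonate on O7, an acetonide across O9/O11 and a silyl ether on O15.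

Key step: step 12

Remarks on the chemistry:
- TBS = tert-butyldimethylsilyl, TMS = trimethylsilyl, Ipc = isopinocampheyl.
- Compounds 7 and 8 are used as E/Z mixtures, because their geometry is erased in step 6.
- The hemiacetal carbon of 14 is uncontrolled and disappears on work-up.
- Descriptors in the names follow the CIP rules for each compound. The letters at C7 and C9 therefore change between some intermediates although no bond at these centres is broken.
- Both enantiomers of Ipc2BOMe, allylmagnesium bromide, di-tert-butyl dicarbonate and ethyl propiolate are taken as commercial reagents.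

Step 1
Reactants: 1 dodecanal
Product: 3 (S)-pentadec-1-en-4-ol, via borinate ester 2 (not isolated)
Conditions: (+)-Ipc2BOMe, CH2=CHCH2MgBr, Et2O, 0 °C to rt; then 1, −78 °C; then NaOH, H2O2, rt
Reagents that add atoms: allylmagnesium bromide C=CC[Mg]Br
Why: Brown allylboration, in which the B-allyldiisopinocampheylborane made in the flask from the (−)-α-pinene-derived borinate transfers allyl through a chair six-membered transition state to the Re face of the aldehyde, which should give the 15S carbinol.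

Step 2
Reactants: 3 (S)-pentadec-1-en-4-ol
Product: 4 (S)-4-(TBSO)pentadec-1-ene
Conditions: TBSCl, imidazole, DMF, rt
Reagents that add atoms: tert-butyldimethylsilyl chloride CC(C)(C)[Si](C)(C)Cl
Why: Imidazole-promoted silylation of a secondary alcohol is routine and protects O15 for the organometallic and hydride steps that follow.

Step 3
Reactants: 4 (S)-4-(TBSO)pentadec-1-ene
Product: 5 (S)-5-(TBSO)hexadecanal
Conditions: Rh(acac)(CO)2 (cat.), Xantphos, CO/H2 (1:1, 10 bar), toluene, 80 °C
Reagents that add atoms: carbon monoxide [C-]#[O+]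
Why: Linear-selective rhodium-catalysed hydroformylation of a terminal alkene with a wide-bite-angle diphosphine puts the formyl carbon C11 on the unsubstituted alkene carbon C12 and leaves the C15 stereocentre and the silyl ether untouched.

Step 4
Reactants: 6 methyl acetoacetate
Product: 7 methyl 3-(trimethylsilyloxy)but-2-enoate
Conditions: TMSCl, Et3N, hexane, rt
Reagents that add atoms: chlorotrimethylsilane C[Si](C)(C)Cl
Why: O-Silylation of the enol of a β-keto ester with a silyl chloride and an amine base is standard silyl enol ether formation.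

Step 5
Reactants: 7 methyl 3-(trimethylsilyloxy)but-2-enoate
Product: 8 1-methoxy-1,3-bis(trimethylsilyloxy)buta-1,3-diene
Conditions: LiN(iPr)2, THF, −78 °C; TMSCl, −78 to 0 °C
Reagents that add atoms: chlorotrimethylsilane C[Si](C)(C)Cl
Why: γ-Deprotonation of the vinylogous ester gives the dienolate, which is silylated on oxygen to the silyl ketene acetal (silyl dienol ether formation).

Step 6
Reactants: 5 (S)-5-(TBSO)hexadecanal; 8 1-methoxy-1,3-bis(trimethylsilyloxy)buta-1,3-diene
Product: 10 methyl (5R,9S)-9-(TBSO)-5-hydroxy-3-oxoicosanoate, via silylated aldol adduct 9 (not isolated)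
Conditions: Ti(OiPr)4 (cat.), (S)-BINOL (cat.), 4 Å molecular sieves, THF, −78 °C to rt; then 1 M HCl, THF, 0 °C
Reagents that add atoms: none
Why: Catalytic enantioselective vinylogous Mukaiyama aldol addition, in which the (S)-BINOL–titanium isopropoxide complex binds the aldehyde and is expected to steer the terminal carbon of the dienol ether (future C10) to the Si face of C11, setting 11R (5R in 10), after which brief dilute acid removes both TMS groups while the secondary TBS ether stays.

Step 7
Reactants: 10 methyl (5R,9S)-9-(TBSO)-5-hydroxy-3-oxoicosanoate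
Product: 12 methyl (3R,5R,9S)-9-(TBSO)-3,5-dihydroxyicosanoate, via diethylboron chelate 11 (not isolated)
Conditions: Et2BOMe, THF/MeOH (4:1), −78 °C; NaBH4, −78 °C; then MeOH co-evaporation
Reagents that add atoms: none
Why: Narasaka–Prasad reduction, in which the diethylboron chelate between O11 and the C9 ketone holds a half-chair that borohydride attacks axially, so that C9 is set by C11 as the 1,3-syn diol.

Step 8
Reactants: 12 methyl (3R,5R,9S)-9-(TBSO)-3,5-dihydroxyicosanoate
Product: 13 methyl 2-[(4R,6R)-6-[(4S)-4-(TBSO)pentadecyl]-2,2-dimethyl-1,3-dioxan-4-yl]acetate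
Conditions: 2,2-dimethoxypropane, PPTS (cat.), CH2Cl2, rt
Reagents that add atoms: 2,2-dimethoxypropane COC(C)(C)OC
Why: Acid-catalysed transacetalisation of a 1,3-syn diol gives the chair acetonide with both ring substituents equatorial, and the mild pyridinium catalyst leaves the TBS ether and the ester alone.

Step 9
Reactants: 13 acetonide ester
Product: 15 2-[(4R,6R)-6-[(4S)-4-(TBSO)pentadecyl]-2,2-dimethyl-1,3-dioxan-4-yl]acetaldehyde, via aluminium hemiacetal 14 (not isolated)
Conditions: iBu2AlH, CH2Cl2, −78 °C; then aqueous potassium sodium tartrate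
Reagents that add atoms: none
Why: Partial reduction of a methyl ester with the aluminium hydride at −78 °C stops at the tetrahedral aluminium hemiacetal, which releases the aldehyde only on aqueous work-up.

Step 10
Reactants: 15 C7 aldehyde
Product: 17 (2S)-1-[(4S,6R)-6-[(4S)-4-(TBSO)pentadecyl]-2,2-dimethyl-1,3-dioxan-4-yl]pent-4-en-2-ol, via borinate ester 16 (not isolated)
Conditions: (−)-Ipc2BOMe, CH2=CHCH2MgBr, Et2O, 0 °C to rt; then 15, −78 °C; then NaOH, H2O2, rt
Reagents that add atoms: allylmagnesium bromide C=CC[Mg]Br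
Why: Brown allylboration under reagent control, in which the allylborane from the (+)-α-pinene-derived borinate attacks the Si face of the C7 aldehyde through the chair transition state, overriding the weak bias of the C9 acetal oxygen and giving the carbinol 1,3-syn to O9 (2S in 17).

Step 11
Reactants: 17 C7 homoallylic alcohol
Product: 18 tert-butyl (2S)-1-[(4R,6R)-6-[(4S)-4-(TBSO)pentadecyl]-2,2-dimethyl-1,3-dioxan-4-yl]pent-4-en-2-yl carbonate
Conditions: Boc2O, DMAP, MeCN, rt
Reagents that add atoms: di-tert-butyl dicarbonate CC(C)(C)OC(=O)OC(=O)OC(C)(C)C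
Why: DMAP-catalysed acylation of the secondary alcohol by the dicarbonate (carbonate formation) installs the internal oxygen nucleophile without touching any stereocentre.

Step 12
Reactants: 18 C7 tert-butyl carbonate
Product: 20 (4R,6R)-4-{[(4R,6R)-6-[(4S)-4-(TBSO)pentadecyl]-2,2-dimethyl-1,3-dioxan-4-yl]methyl}-6-(iodomethyl)-1,3-dioxan-2-one, via dioxanylium bromide 19 (not isolated)
Conditions: IBr, toluene, −85 °C; then aq. Na2S2O3/NaHCO3
Reagents that add atoms: iodine monobromide IBr
Why: Iodine monobromide forms an iodonium ion reversibly on the terminal C4=C5 alkene, and the carbonyl oxygen of the C7 carbonate opens it at the substituted carbon C5 to give the 2-tert-butoxy-1,3-dioxan-2-ylium ion 19, which hands its tert-butyl group to bromide. The closest known reaction type is the electrophile-induced cyclisation of homoallylic tert-butyl carbonates to iodomethyl cyclic carbonates of 1,3-syn diols. The only ring formed, the 1,3-dioxan-2-one made of the carbonate carbon, O7, C7, C6, C5 and O5, closes in the 6-exo mode, with C4 left outside the ring as CH2I. The only new stereocentre, C5, is controlled by C7: in the chair-like transition state the C8 chain on C7 lies equatorial and the complexed alkene takes the other equatorial site, so the CH2I arm ends cis to the C8 chain and O5 is syn to O7. The step needs 1,3-syn diastereoselectivity, Markovnikov 6-exo regioselectivity and attack by the carbonate in preference to the C9 acetal oxygen; the fixed C7 configuration, the low temperature with the reactive IBr and the better nucleophilicity and geometry of the carbonate carbonyl should provide these, and capture of the tert-butyl cation by bromide keeps strong acid away from the acetonide and the silyl ether.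

Step 13
Reactants: 20 iodocarbonate
Product: 22 (2R)-1-[(4S,6R)-6-[(4S)-4-(TBSO)pentadecyl]-2,2-dimethyl-1,3-dioxan-4-yl]-3-[(2R)-oxiran-2-yl]propan-2-ol, via iodo diol 21 (not isolated)
Conditions: K2CO3, MeOH, rt
Reagents that add atoms: none
Why: Carbonate methanolysis followed by intramolecular Williamson etherification, in which the freed O5 alkoxide displaces the primary iodide on C4 (3-exo-tet), so the configuration at C5 is kept because its C–O bond is never broken.

Step 14
Reactants: 22 epoxy alcohol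
Product: 23 (4R,6R)-4-[(2R)-2-(TBSO)-3-[(2R)-oxiran-2-yl]propyl]-6-[(4S)-4-(TBSO)pentadecyl]-2,2-dimethyl-1,3-dioxane
Conditions: TBSCl, imidazole, DMF, rt
Reagents that add atoms: tert-butyldimethylsilyl chloride CC(C)(C)[Si](C)(C)Cl
Why: Standard silylation of the C7 secondary alcohol removes the only acidic proton before the organolithium step, and these mild conditions do not open the terminal epoxide.

Step 15
Reactants: 23 silylated epoxide
Product: 24 ethyl (5S,7S)-7-(TBSO)-8-[(4R,6R)-6-[(4S)-4-(TBSO)pentadecyl]-2,2-dimethyl-1,3-dioxan-4-yl]-5-hydroxyoct-2-ynoate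
Conditions: ethyl propiolate, n-BuLi, THF, −78 °C; BF3·OEt2; then 23, −78 °C
Reagents that add atoms: ethyl propiolate C#CC(=O)OCC
Why: Boron trifluoride-assisted opening of a terminal epoxide by a lithium acetylide (Yamaguchi–Hirao alkynylation) occurs at the unsubstituted carbon C4 at −78 °C, forming C3–C4 and releasing the C5 hydroxyl without affecting the C5 configuration.

Step 16
Reactants: 24 hydroxy ynoate
Product: 25 ethyl (2Z,5S,7S)-7-(TBSO)-8-[(4R,6R)-6-[(4S)-4-(TBSO)pentadecyl]-2,2-dimethyl-1,3-dioxan-4-yl]-5-hydroxyoct-2-enoate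
Conditions: H2 (1 atm), Pd/CaCO3 poisoned with Pb(OAc)2 (Lindlar catalyst), quinoline, EtOAc, rt
Reagents that add atoms: none
Why: Lindlar semi-hydrogenation delivers both hydrogens to one face of the alkyne on the poisoned palladium surface and stops at the Z-alkene needed for ring closure.

Step 17
Reactants: 25 Z-enoate
Product: 27 (6S)-6-[(2R,4R,6R,10S)-2,4,6,10-tetrahydroxyhenicosyl]-5,6-dihydro-2H-pyran-2-one, via pentahydroxy enoate 26 (not isolated)
Conditions: aq. HF (48%), MeCN, rt
Reagents that add atoms: none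
Why: Acid-mediated global deprotection cleaves the two silyl ethers and the acetonide, and the Z-δ-hydroxy enoate then lactonises to the six-membered ring (intramolecular transesterification) with loss of ethanol, no stereocentre being involved.

Compound list
1 | dodecanal | CCCCCCCCCCCC=O | starting material
2 | (4S)-pentadec-1-en-4-yl diisopinocampheylborinate, Ipc groups as in (+)-isopinocampheol | CCCCCCCCCCC[C@H](OB([C@H]1C[C@H]2C[C@@H]([C@@H]1C)C2(C)C)[C@H]1C[C@H]2C[C@@H]([C@@H]1C)C2(C)C)CC=C | intermediate (not isolated)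
3 | (S)-pentadec-1-en-4-ol | CCCCCCCCCCC[C@H](O)CC=C | intermediate
4 | (S)-4-(tert-butyldimethylsilyloxy)pentadec-1-ene | CCCCCCCCCCC[C@H](O[Si](C)(C)C(C)(C)C)CC=C | intermediate
5 | (S)-5-(tert-butyldimethylsilyloxy)hexadecanal | CCCCCCCCCCC[C@H](O[Si](C)(C)C(C)(C)C)CCCC=O | intermediate
6 | methyl acetoacetate | CC(=O)CC(=O)OC | starting material
7 | methyl 3-(trimethylsilyloxy)but-2-enoate (E/Z mixture) | CC(O[Si](C)(C)C)=CC(=O)OC | intermediate
8 | 1-methoxy-1,3-bis(trimethylsilyloxy)buta-1,3-diene (E/Z mixture) | C=C(O[Si](C)(C)C)C=C(OC)O[Si](C)(C)C | intermediate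
9 | methyl (5R,9S)-9-(tert-butyldimethylsilyloxy)-3,5-bis(trimethylsilyloxy)icos-2-enoate | CCCCCCCCCCC[C@H](O[Si](C)(C)C(C)(C)C)CCC[C@@H](O[Si](C)(C)C)CC(O[Si](C)(C)C)=CC(=O)OC | intermediate (not isolated)
10 | methyl (5R,9S)-9-(tert-butyldimethylsilyloxy)-5-hydroxy-3-oxoicosanoate | CCCCCCCCCCC[C@H](O[Si](C)(C)C(C)(C)C)CCC[C@@H](O)CC(=O)CC(=O)OC | intermediate
11 | methyl (5R,9S)-9-(tert-butyldimethylsilyloxy)-5-(diethylboryloxy)-3-oxoicosanoate (boron chelated to the C3 ketone) | CCCCCCCCCCC[C@H](O[Si](C)(C)C(C)(C)C)CCC[C@@H](OB(CC)CC)CC(=O)CC(=O)OC | intermediate (not isolated)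
12 | methyl (3R,5R,9S)-9-(tert-butyldimethylsilyloxy)-3,5-dihydroxyicosanoate | CCCCCCCCCCC[C@H](O[Si](C)(C)C(C)(C)C)CCC[C@@H](O)C[C@@H](O)CC(=O)OC | intermediate
13 | methyl 2-[(4R,6R)-6-[(4S)-4-(tert-butyldimethylsilyloxy)pentadecyl]-2,2-dimethyl-1,3-dioxan-4-yl]acetate | CCCCCCCCCCC[C@H](O[Si](C)(C)C(C)(C)C)CCC[C@@H]1C[C@H](CC(=O)OC)OC(C)(C)O1 | intermediate
14 | diisobutylaluminium methyl hemiacetal of 15 (hemiacetal carbon unassigned, other centres as in 13) | CCCCCCCCCCC[C@H](O[Si](C)(C)C(C)(C)C)CCC[C@@H]1C[C@H](CC(OC)O[Al](CC(C)C)CC(C)C)OC(C)(C)O1 | intermediate (not isolated)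
15 | 2-[(4R,6R)-6-[(4S)-4-(tert-butyldimethylsilyloxy)pentadecyl]-2,2-dimethyl-1,3-dioxan-4-yl]acetaldehyde | CCCCCCCCCCC[C@H](O[Si](C)(C)C(C)(C)C)CCC[C@@H]1C[C@H](CC=O)OC(C)(C)O1 | intermediate
16 | diisopinocampheylborinate of 17, Ipc groups as in (−)-isopinocampheol | CCCCCCCCCCC[C@H](O[Si](C)(C)C(C)(C)C)CCC[C@@H]1C[C@H](C[C@H](CC=C)OB([C@@H]2C[C@@H]3C[C@H]([C@H]2C)C3(C)C)[C@@H]2C[C@@H]3C[C@H]([C@H]2C)C3(C)C)OC(C)(C)O1 | intermediate (not isolated)
17 | (2S)-1-[(4S,6R)-6-[(4S)-4-(tert-butyldimethylsilyloxy)pentadecyl]-2,2-dimethyl-1,3-dioxan-4-yl]pent-4-en-2-ol | CCCCCCCCCCC[C@H](O[Si](C)(C)C(C)(C)C)CCC[C@@H]1C[C@H](C[C@H](CC=C)O)OC(C)(C)O1 | intermediate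
18 | tert-butyl (2S)-1-[(4R,6R)-6-[(4S)-4-(tert-butyldimethylsilyloxy)pentadecyl]-2,2-dimethyl-1,3-dioxan-4-yl]pent-4-en-2-yl carbonate | CCCCCCCCCCC[C@H](O[Si](C)(C)C(C)(C)C)CCC[C@@H]1C[C@H](C[C@H](CC=C)OC(=O)OC(C)(C)C)OC(C)(C)O1 | intermediate (key-step precursor)
19 | 2-tert-butoxy-1,3-dioxan-2-ylium bromide corresponding to 20 (ring substituents cis, all centres as in 20) | CCCCCCCCCCC[C@H](O[Si](C)(C)C(C)(C)C)CCC[C@@H]1C[C@H](C[C@@H]2C[C@H](CI)O[C+](OC(C)(C)C)O2)OC(C)(C)O1.[Br-] | intermediate (not isolated)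
20 | (4R,6R)-4-{[(4R,6R)-6-[(4S)-4-(tert-butyldimethylsilyloxy)pentadecyl]-2,2-dimethyl-1,3-dioxan-4-yl]methyl}-6-(iodomethyl)-1,3-dioxan-2-one | CCCCCCCCCCC[C@H](O[Si](C)(C)C(C)(C)C)CCC[C@@H]1C[C@H](C[C@@H]2C[C@H](CI)OC(=O)O2)OC(C)(C)O1 | intermediate (key-step product)
21 | iodo diol: 20 without the carbonate carbonyl (free syn 5-OH and 7-OH, iodide on C4, other centres as in 20) | CCCCCCCCCCC[C@H](O[Si](C)(C)C(C)(C)C)CCC[C@@H]1C[C@H](C[C@@H](O)C[C@H](CI)O)OC(C)(C)O1 | intermediate (not isolated)
22 | (2R)-1-[(4S,6R)-6-[(4S)-4-(tert-butyldimethylsilyloxy)pentadecyl]-2,2-dimethyl-1,3-dioxan-4-yl]-3-[(2R)-oxiran-2-yl]propan-2-ol | CCCCCCCCCCC[C@H](O[Si](C)(C)C(C)(C)C)CCC[C@@H]1C[C@H](C[C@@H](O)C[C@@H]2CO2)OC(C)(C)O1 | intermediate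
23 | (4R,6R)-4-[(2R)-2-(tert-butyldimethylsilyloxy)-3-[(2R)-oxiran-2-yl]propyl]-6-[(4S)-4-(tert-butyldimethylsilyloxy)pentadecyl]-2,2-dimethyl-1,3-dioxane | CCCCCCCCCCC[C@H](O[Si](C)(C)C(C)(C)C)CCC[C@@H]1C[C@H](C[C@@H](O[Si](C)(C)C(C)(C)C)C[C@@H]2CO2)OC(C)(C)O1 | intermediate
24 | ethyl (5S,7S)-7-(tert-butyldimethylsilyloxy)-8-[(4R,6R)-6-[(4S)-4-(tert-butyldimethylsilyloxy)pentadecyl]-2,2-dimethyl-1,3-dioxan-4-yl]-5-hydroxyoct-2-ynoate | CCCCCCCCCCC[C@H](O[Si](C)(C)C(C)(C)C)CCC[C@@H]1C[C@H](C[C@@H](O[Si](C)(C)C(C)(C)C)C[C@@H](O)CC#CC(=O)OCC)OC(C)(C)O1 | intermediate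
25 | ethyl (2Z,5S,7S)-7-(tert-butyldimethylsilyloxy)-8-[(4R,6R)-6-[(4S)-4-(tert-butyldimethylsilyloxy)pentadecyl]-2,2-dimethyl-1,3-dioxan-4-yl]-5-hydroxyoct-2-enoate | CCCCCCCCCCC[C@H](O[Si](C)(C)C(C)(C)C)CCC[C@@H]1C[C@H](C[C@@H](O[Si](C)(C)C(C)(C)C)C[C@@H](O)C/C=C\C(=O)OCC)OC(C)(C)O1 | intermediate
26 | ethyl (2Z,5S,7S,9R,11R,15S)-5,7,9,11,15-pentahydroxyhexacos-2-enoate | CCCCCCCCCCC[C@H](O)CCC[C@@H](O)C[C@@H](O)C[C@@H](O)C[C@@H](O)C/C=C\C(=O)OCC | intermediate (not isolated)
27 | (6S)-6-[(2R,4R,6R,10S)-2,4,6,10-tetrahydroxyhenicosyl]-5,6-dihydro-2H-pyran-2-one | CCCCCCCCCCC[C@H](O)CCC[C@@H](O)C[C@@H](O)C[C@@H](O)C[C@@H]1CC=CC(=O)O1 | target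

Total step count: 17. Longest linear sequence: 15 steps from dodecanal (steps 1–3 and 6–17); steps 4 and 5 prepare the dienol ether in a side branch.

Steps most likely to fail

Step 12. The cyclisation could lose its 1,3-syn control if the mixture warms. The C9 acetal oxygen could capture the iodonium ion in place of the carbonate. Traces of hydrogen bromide could also strip the acetonide. The fallback sets out from 17 and comes back to the route at 27, setting C5 by thermodynamic acetal formation. Cross-metathesis of 17 with methyl acrylate (second-generation Hoveyda–Grubbs catalyst, CH2Cl2, 40 °C) should give the (E)-δ-hydroxy enoate F1. Benzaldehyde and KOtBu in THF at 0 °C then let the hemiacetal alkoxide add to the enoate in conjugate fashion under equilibrating conditions, giving the all-cis benzylidene acetal ester F2 with O5 syn to O7. Reduction with iBu2AlH at −78 °C gives the aldehyde F3. Still–Gennari olefination (methyl bis(2,2,2-trifluoroethyl)phosphonoacetate, KN(SiMe3)2, 18-crown-6, THF, −78 °C) gives the Z-enoate F4. Aqueous HCl in methanol removes both acetals and the silyl ether and closes the lactone to 27.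

Step 15. The lithium acetylide of ethyl propiolate decomposes if the mixture warms, and BF3 may open the acetonide or rearrange the epoxide before the acetylide attacks. The fallback sets out from 23 and comes back at 27, building the lactone by ring-closing metathesis. Copper-catalysed opening of 23 with CH2=CHMgBr (CuI cat., THF, −40 °C) should give the homoallylic alcohol F5. Acryloyl chloride and Et3N in CH2Cl2 at 0 °C give the acrylate F6. The second-generation Grubbs catalyst (CH2Cl2, 40 °C) closes the protected dihydropyranone F7. Aqueous HF in MeCN, as in step 17, gives 27.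

Step 6. Facial selectivity of the titanium–BINOL catalyst on an unbranched aliphatic aldehyde may be insufficient, and the catalyst may turn over slowly. The resulting C11 epimers would be hard to remove because the nearest stereocentre, C15, is remote. The configuration at C11 is to be checked on 10 by Mosher ester analysis. The fallback sets out from 5 and comes back at 10, setting C11 by ketone hydrogenation. SnCl2-catalysed Roskamp homologation of 5 with methyl diazoacetate (CH2Cl2, rt) should give the β-keto ester F8. Noyori hydrogenation (H2, RuCl2[(R)-BINAP], MeOH) gives the (3R)-β-hydroxy ester F9. Claisen condensation of F9 with an excess of the lithium enolate of methyl acetate (LiN(iPr)2, THF, −78 to −30 °C) gives 10.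

Further compounds
F1 | step 12 | methyl (E)-δ-hydroxy enoate from cross-metathesis of 17 with methyl acrylate (C3 ester, C4=C5 E, centres as in 17) | CCCCCCCCCCC[C@H](O[Si](C)(C)C(C)(C)C)CCC[C@@H]1C[C@H](C[C@H](C/C=C/C(=O)OC)O)OC(C)(C)O1
F2 | step 12 | all-cis 2-phenyl-1,3-dioxane (benzylidene acetal across O5 and O7) bearing CH2CO2Me on C5, other centres as in 17 | CCCCCCCCCCC[C@H](O[Si](C)(C)C(C)(C)C)CCC[C@@H]1C[C@H](C[C@@H]2C[C@H](CC(=O)OC)O[C@H](c3ccccc3)O2)OC(C)(C)O1
F3 | step 12 | C3 aldehyde corresponding to F2 | CCCCCCCCCCC[C@H](O[Si](C)(C)C(C)(C)C)CCC[C@@H]1C[C@H](C[C@@H]2C[C@H](CC=O)O[C@H](c3ccccc3)O2)OC(C)(C)O1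
F4 | step 12 | methyl (Z)-enoate from olefination of F3 (C2=C3 Z, benzylidene and acetonide retained) | CCCCCCCCCCC[C@H](O[Si](C)(C)C(C)(C)C)CCC[C@@H]1C[C@H](C[C@@H]2C[C@H](C/C=C\C(=O)OC)O[C@H](c3ccccc3)O2)OC(C)(C)O1
F5 | step 15 | C5 homoallylic alcohol from vinyl opening of 23 (C2=C3 terminal alkene, centres as in 23) | CCCCCCCCCCC[C@H](O[Si](C)(C)C(C)(C)C)CCC[C@@H]1C[C@H](C[C@@H](O[Si](C)(C)C(C)(C)C)C[C@@H](O)CC=C)OC(C)(C)O1
F6 | step 15 | acrylate ester of F5 | CCCCCCCCCCC[C@H](O[Si](C)(C)C(C)(C)C)CCC[C@@H]1C[C@H](C[C@@H](O[Si](C)(C)C(C)(C)C)C[C@@H](OC(=O)C=C)CC=C)OC(C)(C)O1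
F7 | step 15 | protected target: 27 with TBS on O7 and O15 and the acetonide on O9/O11 | CCCCCCCCCCC[C@H](O[Si](C)(C)C(C)(C)C)CCC[C@@H]1C[C@H](C[C@@H](O[Si](C)(C)C(C)(C)C)C[C@@H]2CC=CC(=O)O2)OC(C)(C)O1
F8 | step 6 | methyl (7S)-7-(tert-butyldimethylsilyloxy)-3-oxooctadecanoate | CCCCCCCCCCC[C@H](O[Si](C)(C)C(C)(C)C)CCCC(=O)CC(=O)OC
F9 | step 6 | methyl (3R,7S)-7-(tert-butyldimethylsilyloxy)-3-hydroxyoctadecanoate | CCCCCCCCCCC[C@H](O[Si](C)(C)C(C)(C)C)CCC[C@@H](O)CC(=O)OC
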